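**Plan**

1. Retrosynthesis: the butenolide is cut at C12=C13 (Wittig, then double-bond shift into the ring); C4–CH3 and C5–H are cut by reductive methylation of a Δ4-19-ester; C1–C10 and C4=C5 are cut together; ring B is cut at C6–C7 and C8–C9 (Diels–Alder).
2. Forward: ring B is made first, by a catalytic enantioselective Diels–Alder reaction that also delivers the C5–O/C10 silyl enol ether; ring A follows in one operation, the C10 enolate adding to C1 of a 2-phosphonopenta-2,4-dienoate and the C4 phosphonate carbanion olefinating the C5 ketone; the side chain is finished last.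
3. Enabling feature: ring A is a carbocycle annulated on the C5–C10 bond of ring B, C10 is a methyl-bearing quaternary carbon next to C5, and C4 carries the C19 carboxyl; C10 and C5 can therefore be the enolate carbon and the carbonyl carbon of one ring-B ketone, while C1 is the δ-carbon and C4 the carboxyl- and phosphoryl-stabilised carbanion of one C1–C4 reagent.
4. Stereochemistry: C9 and the absolute configuration come from the Diels–Alder catalyst; C10 from attack anti to the C9 chain; C5 and C4 from the dissolving-metal step (axial protonation, methyl anti to C20); C8 from equilibration to the equatorial ester.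
5. Helpers: the ring-B ketone oxygen (lost as phosphate), the C2=C3 bond (hydrogenated), the silyl groups and the tert-butyl esters (removed at the end).

Key step: step 6

Remark: labdane numbering (C1–C20) is used for all intermediates; 1, 2, 6, 9, 10 and 20 are taken as catalogue compounds; from step 3 to step 8 the C8 ester is carried in the endo-derived 8,9-cis configuration, and any partial equilibration before step 9 is without consequence because step 9 sets C8 thermodynamically.

**Route**

Step 1
Reactants: 1 3-[(tert-butyldimethylsilyl)oxy]propanal; 2 3-(triphenyl-λ5-phosphanylidene)butan-2-one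
Product: 3 (3E)-6-[(tert-butyldimethylsilyl)oxy]-3-methylhex-3-en-2-one
Conditions: toluene, 90 °C
Reagents that add atoms: none
Why: Wittig olefination with the stabilised acyl ylide should give the trisubstituted enone with the E geometry (acyl group trans to C11), which later places the C9 chain on the outside of the diene, and no stereocentre is formed.

Step 2
Reactants: 3 (3E)-6-[(tert-butyldimethylsilyl)oxy]-3-methylhex-3-en-2-one
Product: 5 (3E)-6-[(tert-butyldimethylsilyl)oxy]-3-methyl-2-[(triisopropylsilyl)oxy]hexa-1,3-diene, via lithium dienolate 4 (not isolated)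
Conditions: LDA, THF, −78 °C; then TIPSOTf, −78 → 0 °C
Reagents that add atoms: triisopropylsilyl trifluoromethanesulfonate, CC(C)[Si](C(C)C)(C(C)C)OS(=O)(=O)C(F)(F)F
Why: Kinetic deprotonation of the methyl ketone by LDA gives the cross-conjugated lithium dienolate 4, and O-silylation with the silyl triflate then gives the 2-silyloxy diene (silyl enol ether formation) without touching the C9=C10 geometry or the silyl ether.

Step 3
Reactants: 5 (3E)-6-[(tert-butyldimethylsilyl)oxy]-3-methyl-2-[(triisopropylsilyl)oxy]hexa-1,3-diene; 6 2,2,2-trifluoroethyl acrylate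
Product: 7 2,2,2-trifluoroethyl (1S,2S)-2-{2-[(tert-butyldimethylsilyl)oxy]ethyl}-3-methyl-4-[(triisopropylsilyl)oxy]cyclohex-3-ene-1-carboxylate
Conditions: (R)-1-(o-tolyl)-3,3-diphenyltetrahydro-1H,3H-pyrrolo[1,2-c][1,3,2]oxazaborole (20 mol%), HN(SO2CF3)2 (20 mol%), CH2Cl2, −78 → −20 °C
Reagents that add atoms: none
Why: Oxazaborolidinium-catalysed Diels–Alder reaction in which the 2-silyloxy group directs C6 to the acrylate β-carbon, the endo transition state places the ester cis to the C9 chain, and the catalyst bound to the acrylate carbonyl (α-C–H···O contact) should leave the Re face of the α-carbon open, so that C8 (S) and with it C9 (S) are set and the ring double bond arrives as the C5–O/C10 silyl enol ether.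

Step 4
Reactants: 7 2,2,2-trifluoroethyl (1S,2S)-2-{2-[(tert-butyldimethylsilyl)oxy]ethyl}-3-methyl-4-[(triisopropylsilyl)oxy]cyclohex-3-ene-1-carboxylate
Product: 8 tert-butyl (1S,2S)-2-{2-[(tert-butyldimethylsilyl)oxy]ethyl}-3-methyl-4-[(triisopropylsilyl)oxy]cyclohex-3-ene-1-carboxylate
Conditions: LiOtBu (1.5 equiv), THF, 0 °C → rt
Reagents that add atoms: lithium tert-butoxide, [Li+].[O-]C(C)(C)C
Why: Alkoxide transesterification of the activated trifluoroethyl ester (trifluoroethoxide being the better leaving group and the poorer nucleophile) should give the tert-butyl ester needed for steps 8 and 13, while the hindered triisopropylsilyl enol ether and the silyl ether are inert to lithium tert-butoxide and the cis C8/C9 relationship, the more stable one while the C9 chain is pseudoaxial, is kept.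

Step 5
Reactants: 9 acrolein; 10 tert-butyl 2-(diethoxyphosphoryl)acetate
Product: 11 tert-butyl 2-(diethoxyphosphoryl)penta-2,4-dienoate
Conditions: TiCl4, N-methylmorpholine, THF, 0 °C
Reagents that add atoms: none
Why: Knoevenagel condensation mediated by TiCl4 and a tertiary amine should convert the phosphonoacetate and acrolein into the 2-phosphono-2,4-dienoate, which is used at once because it is prone to dimerise, and neither a stereocentre nor a defined C3=C4 geometry is needed.

Step 6
Reactants: 8 tert-butyl (1S,2S)-2-{2-[(tert-butyldimethylsilyl)oxy]ethyl}-3-methyl-4-[(triisopropylsilyl)oxy]cyclohex-3-ene-1-carboxylate; 11 tert-butyl 2-(diethoxyphosphoryl)penta-2,4-dienoate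
Product: 14 ring-A dienoate (di-tert-butyl 12-silyloxy-13,14,15,16,18-pentanorlabda-2,4-diene-17,19-dioate), via cesium enolate 12 (not isolated), via open-chain phosphonate carbanion 13 (not isolated)
Conditions: CsF (1.5 equiv), 18-crown-6 (0.2 equiv), 11 (1.5 equiv), DMF–THF, 0 → 50 °C
Reagents that add atoms: none
Why: Proposed new method: CsF unmasks the regiodefined cesium enolate 12, whose C10 adds to the terminal δ-carbon (C1) of the doubly activated diene 11 (vinylogous Michael addition), and the resulting phosphoryl- and ester-stabilised allyl carbanion 13 then olefinates the C5 ketone intramolecularly (Horner–Wadsworth–Emmons), so that C1–C10 and C4=C5 are formed in one flask with loss of cesium diethyl phosphate. The closest known reaction types are the cyclohexadiene annulation of ketone enolates with buta-1,3-dienyltriphenylphosphonium salts (terminal conjugate addition, then intramolecular Wittig) and the tandem Michael/Horner–Wadsworth–Emmons annulation with 2-phosphonoacrylates, and the reagent here merges the two by carrying the C19 ester on the phosphonate carbon. Ring A is closed by 6-exo-trig addition of the C4 carbanion to the C5 carbonyl followed by syn-elimination of phosphate, the cis C2=C3 geometry needed in the ring being reached by rotation within the delocalised allyl anion. The one new stereocentre, quaternary C10, is controlled by C9: allylic 1,2-strain with the C10 methyl holds the C9 chain pseudoaxial in the enolate, so C1 should enter from the opposite (α) face and C20 end up β, cis to C11. The step needs δ- over β-addition, C- over O-alkylation and reaction at C10 instead of C6: the β-adduct cannot olefinate (it would need a four-membered ring) and reverts, whereas the δ-adduct is removed irreversibly by the olefination, the soft dienyl acceptor favours carbon, and the position of the enolate is fixed by the silyl enol ether made in step 3.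

Step 7
Reactants: 14 ring-A dienoate
Product: 15 di-tert-butyl 12-[(tert-butyldimethylsilyl)oxy]-13,14,15,16,18-pentanorlabd-4-ene-17,19-dioate
Conditions: H2 (1 atm), RhCl(PPh3)3 (5 mol%), benzene–EtOH, rt
Reagents that add atoms: none
Why: Homogeneous hydrogenation with RhCl(PPh3)3 should saturate the cis-disubstituted C2=C3 bond and leave the tetrasubstituted C4=C5 enoate, which gives the Δ4-19-ester needed for reductive alkylation without forming a stereocentre.

Step 8
Reactants: 15 di-tert-butyl 12-[(tert-butyldimethylsilyl)oxy]-13,14,15,16,18-pentanorlabd-4-ene-17,19-dioate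
Product: 17 8β-ester of di-tert-butyl 12-[(tert-butyldimethylsilyl)oxy]-13,14,15,16-tetranorlabdane-17,19-dioate, via lithium ester enolate 16 (not isolated)
Conditions: Li (2.5 equiv), NH3–THF, t-BuOH (1 equiv), −78 °C; isoprene; then MeI, −78 → −33 °C
Reagents that add atoms: iodomethane, CI
Why: Birch-type reductive alkylation of the α,β-unsaturated ester, in which axial protonation of the C5 carbanion from the α face by tert-butanol should set the trans ring fusion (5α-H, anti to C20) and methylation of the exocyclic lithium ester enolate 16 from the α face, anti to the 1,3-diaxial C20 methyl, should leave the C19 ester axial (4β) and the new methyl equatorial (4α), while limited lithium and a single equivalent of proton source spare the saturated tert-butyl ester and the silyl ether.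

Step 9
Reactants: 17 8β-ester of di-tert-butyl 12-[(tert-butyldimethylsilyl)oxy]-13,14,15,16-tetranorlabdane-17,19-dioate
Product: 18 8α-ester of di-tert-butyl 12-[(tert-butyldimethylsilyl)oxy]-13,14,15,16-tetranorlabdane-17,19-dioate
Conditions: t-BuOK (0.5 equiv), t-BuOH–THF, 50 °C
Reagents that add atoms: none
Why: Base-mediated epimerisation through the C17 ester enolate should move the axial 8β ester, which is 1,3-diaxial to C20, to the equatorial 8α position trans to the C9 chain (thermodynamic control), and C4, which has no α-hydrogen, is untouched.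

Step 10
Reactants: 18 8α-ester of di-tert-butyl 12-[(tert-butyldimethylsilyl)oxy]-13,14,15,16-tetranorlabdane-17,19-dioate
Product: 19 di-tert-butyl 12-hydroxy-13,14,15,16-tetranorlabdane-17,19-dioate
Conditions: TBAF, THF, 0 °C → rt
Reagents that add atoms: none
Why: Fluoride-mediated desilylation should free the primary C12 alcohol without touching the tert-butyl esters or any stereocentre.

Step 11
Reactants: 19 di-tert-butyl 12-hydroxy-13,14,15,16-tetranorlabdane-17,19-dioate; 20 3-(triphenyl-λ5-phosphanylidene)dihydrofuran-2(3H)-one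
Product: 22 di-tert-butyl (12E)-labd-12-en-16,15-olide-17,19-dioate, via C12 aldehyde 21 (not isolated)
Conditions: Dess–Martin periodinane, NaHCO3, CH2Cl2, 0 °C → rt; then 20, 40 °C
Reagents that add atoms: none
Why: Dess–Martin oxidation to the aldehyde 21 followed in the same flask by Wittig olefination with the stabilised lactone ylide should give the (E)-α-alkylidene lactone, the bicarbonate taking up the acetic acid that would otherwise protonate the ylide, and no ring stereocentre is affected.

Step 12
Reactants: 22 di-tert-butyl (12E)-labd-12-en-16,15-olide-17,19-dioate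
Product: 23 di-tert-butyl labd-13-en-16,15-olide-17,19-dioate
Conditions: RhCl3·3H2O (10 mol%), EtOH, 80 °C
Reagents that add atoms: none
Why: Rhodium hydride-mediated double-bond migration (hydrometalation and β-hydride elimination) should move the exocyclic C12=C13 bond into the ring and give the more stable endocyclic α-alkyl butenolide (C13=C14), with no stereocentre affected.

Step 13
Reactants: 23 di-tert-butyl labd-13-en-16,15-olide-17,19-dioate
Product: 24 labd-13-en-16,15-olide-17,19-dioic acid (target)
Conditions: CF3CO2H–CH2Cl2 (1:1), rt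
Reagents that add atoms: none
Why: Acidolysis of both tert-butyl esters by alkyl–oxygen cleavage (tert-butyl cation lost as 2-methylpropene), a pathway that is insensitive to the steric shielding of the axial C19 ester and leaves the butenolide intact, should give the diacid.

**Compound list**

1 | 3-[(tert-butyldimethylsilyl)oxy]propanal | O=CCCO[Si](C)(C)C(C)(C)C | starting material
2 | 3-(triphenyl-λ5-phosphanylidene)butan-2-one | CC(=O)C(C)=P(c1ccccc1)(c1ccccc1)c1ccccc1 | starting material
3 | (3E)-6-[(tert-butyldimethylsilyl)oxy]-3-methylhex-3-en-2-one | CC(=O)/C(C)=C/CCO[Si](C)(C)C(C)(C)C | intermediate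
4 | lithium cross-conjugated dienolate of 3 | [Li+].C=C([O-])/C(C)=C/CCO[Si](C)(C)C(C)(C)C | intermediate
5 | (3E)-6-[(tert-butyldimethylsilyl)oxy]-3-methyl-2-[(triisopropylsilyl)oxy]hexa-1,3-diene | C=C(O[Si](C(C)C)(C(C)C)C(C)C)/C(C)=C/CCO[Si](C)(C)C(C)(C)C | intermediate
6 | 2,2,2-trifluoroethyl acrylate | C=CC(=O)OCC(F)(F)F | starting material
7 | 2,2,2-trifluoroethyl (1S,2S)-2-{2-[(tert-butyldimethylsilyl)oxy]ethyl}-3-methyl-4-[(triisopropylsilyl)oxy]cyclohex-3-ene-1-carboxylate (ring B; ester cis to the C9 chain) | CC1=C(O[Si](C(C)C)(C(C)C)C(C)C)CC[C@H](C(=O)OCC(F)(F)F)[C@@H]1CCO[Si](C)(C)C(C)(C)C | intermediate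
8 | tert-butyl (1S,2S)-2-{2-[(tert-butyldimethylsilyl)oxy]ethyl}-3-methyl-4-[(triisopropylsilyl)oxy]cyclohex-3-ene-1-carboxylate | CC1=C(O[Si](C(C)C)(C(C)C)C(C)C)CC[C@H](C(=O)OC(C)(C)C)[C@@H]1CCO[Si](C)(C)C(C)(C)C | intermediate
9 | acrolein (prop-2-enal) | C=CC=O | starting material
10 | tert-butyl 2-(diethoxyphosphoryl)acetate | CCOP(=O)(OCC)CC(=O)OC(C)(C)C | starting material
11 | tert-butyl 2-(diethoxyphosphoryl)penta-2,4-dienoate (E/Z mixture) | C=CC=C(C(=O)OC(C)(C)C)P(=O)(OCC)OCC | intermediate
12 | cesium enolate of the ring-B ketone (C5–O−, C5=C10), from 8 | [Cs+].CC1=C([O-])CC[C@H](C(=O)OC(C)(C)C)[C@@H]1CCO[Si](C)(C)C(C)(C)C | intermediate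
13 | cesium salt of the 1,6-adduct: ring-B ketone carrying at C10 (trans to the C9 chain) the CH2–CH=CH–C(−)(PO(OEt)2)CO2tBu chain | [Cs+].C[C@]1(CC=C[C-](C(=O)OC(C)(C)C)P(=O)(OCC)OCC)C(=O)CC[C@H](C(=O)OC(C)(C)C)[C@@H]1CCO[Si](C)(C)C(C)(C)C | intermediate
14 | di-tert-butyl 12-[(tert-butyldimethylsilyl)oxy]-13,14,15,16,18-pentanorlabda-2,4-diene-17,19-dioate (8β-ester, 9β-chain, 10β-methyl) | C[C@]12CC=CC(C(=O)OC(C)(C)C)=C1CC[C@H](C(=O)OC(C)(C)C)[C@@H]2CCO[Si](C)(C)C(C)(C)C | intermediate
15 | di-tert-butyl 12-[(tert-butyldimethylsilyl)oxy]-13,14,15,16,18-pentanorlabd-4-ene-17,19-dioate (8β-ester, 9β-chain, 10β-methyl) | C[C@]12CCCC(C(=O)OC(C)(C)C)=C1CC[C@H](C(=O)OC(C)(C)C)[C@@H]2CCO[Si](C)(C)C(C)(C)C | intermediate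
16 | lithium enolate of the C19 tert-butyl ester (C4=C19, 5α-H) | [Li+].C[C@]12CCCC(=C([O-])OC(C)(C)C)[C@@H]1CC[C@H](C(=O)OC(C)(C)C)[C@@H]2CCO[Si](C)(C)C(C)(C)C | intermediate
17 | di-tert-butyl 12-[(tert-butyldimethylsilyl)oxy]-13,14,15,16-tetranorlabdane-17,19-dioate (4α-methyl, 4β-ester, 5α-H, 8β-ester, 9β-chain, 10β-methyl) | C[C@]12CCC[C@](C)(C(=O)OC(C)(C)C)[C@@H]1CC[C@H](C(=O)OC(C)(C)C)[C@@H]2CCO[Si](C)(C)C(C)(C)C | intermediate
18 | di-tert-butyl 12-[(tert-butyldimethylsilyl)oxy]-13,14,15,16-tetranorlabdane-17,19-dioate (4α-methyl, 4β-ester, 5α-H, 8α-ester, 9β-chain, 10β-methyl) | C[C@]12CCC[C@](C)(C(=O)OC(C)(C)C)[C@@H]1CC[C@@H](C(=O)OC(C)(C)C)[C@@H]2CCO[Si](C)(C)C(C)(C)C | intermediate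
19 | di-tert-butyl 12-hydroxy-13,14,15,16-tetranorlabdane-17,19-dioate (configuration as in 18) | C[C@]12CCC[C@](C)(C(=O)OC(C)(C)C)[C@@H]1CC[C@@H](C(=O)OC(C)(C)C)[C@@H]2CCO | intermediate
20 | 3-(triphenyl-λ5-phosphanylidene)dihydrofuran-2(3H)-one | O=C1OCCC1=P(c1ccccc1)(c1ccccc1)c1ccccc1 | starting material
21 | di-tert-butyl 12-oxo-13,14,15,16-tetranorlabdane-17,19-dioate (C12 aldehyde) | C[C@]12CCC[C@](C)(C(=O)OC(C)(C)C)[C@@H]1CC[C@@H](C(=O)OC(C)(C)C)[C@@H]2CC=O | intermediate
22 | di-tert-butyl (12E)-labd-12-en-16,15-olide-17,19-dioate (α-alkylidene lactone) | C[C@]12CCC[C@](C)(C(=O)OC(C)(C)C)[C@@H]1CC[C@@H](C(=O)OC(C)(C)C)[C@@H]2C/C=C1\CCOC1=O | intermediate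
23 | di-tert-butyl labd-13-en-16,15-olide-17,19-dioate | C[C@]12CCC[C@](C)(C(=O)OC(C)(C)C)[C@@H]1CC[C@@H](C(=O)OC(C)(C)C)[C@@H]2CCC1=CCOC1=O | intermediate
24 | labd-13-en-16,15-olide-17,19-dioic acid (4α-methyl, 4β-CO2H, 5α-H, 8α-CO2H, 9β-side chain, 10β-methyl; CNP0478950.1) | C[C@]12CCC[C@](C)(C(=O)O)[C@@H]1CC[C@@H](C(=O)O)[C@@H]2CCC1=CCOC1=O | target

**Summary**

Total step count: 13. Longest linear sequence: 12 steps (1, 2, 3, 4, 6, 7, 8, 9, 10, 11, 12, 13); step 5 is a one-step side branch.

Steps most likely to fail:

Step 6 (Proposed new method). What may go wrong: addition of the enolate at the β-carbon or through oxygen, dimerisation of the dienyl phosphonate before it is captured, or slow olefination of the hindered C5 ketone by the stabilised carbanion. The fallback sets out from 8 and comes back at 15, making the two bonds one after the other by known reactions. The fluoride-released enolate of 8 is alkylated at C10, anti to the C9 chain, with an excess of 1,3-diiodopropane (CsF, DMF) to give the 10-(3-iodopropyl) ketone F1. This iodide alkylates the sodium salt of 10 (NaH, THF–DMF) to give the keto phosphonate F2. NaH in THF at reflux then closes ring A by intramolecular Horner–Wadsworth–Emmons olefination of the C5 ketone and gives 15 directly, so that step 7 is not needed.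

Step 8. What may go wrong: protonation of C5 from the β face (cis ring fusion), or reduction, enolisation and methylation at the saturated C17 ester. The fallback sets out from 15 and comes back at 17, replacing the dissolving-metal step by deconjugative alkylation and hydrogenation. LDA (1.05 equiv) in THF–DMPU at −78 °C removes the γ-hydrogen at C6, and MeI alkylates the extended enolate at C4 from the α face to give the 4α-methyl Δ5-ester F3. Hydrogenation over Pd/C in EtOAc from the α face, anti to C20 and the axial C19 ester, then sets 5α-H and gives 17.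

Step 12. What may go wrong: incomplete or unselective double-bond migration (exocyclic/endocyclic mixture), or acid-induced loss of tert-butyl groups in hot ethanol. The fallback sets out from 19 and comes back at 23, building the butenolide by alkylation and sulfoxide elimination instead of olefination and isomerisation. Appel-type iodination (I2, PPh3, imidazole) converts 19 into the C12 iodide F4. The lithium enolate of 3-(phenylsulfanyl)dihydrofuran-2(3H)-one (LiHMDS, THF–HMPA) is alkylated by F4 to give the α-phenylsulfanyl lactone F5. mCPBA at −78 °C gives the sulfoxide F6, and thermal syn-elimination toward the ring methylene (toluene, 110 °C) gives the endocyclic butenolide 23.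

Further compounds
F1 | step 6 | tert-butyl 2-{2-[(tert-butyldimethylsilyl)oxy]ethyl}-3-(3-iodopropyl)-3-methyl-4-oxocyclohexane-1-carboxylate (iodopropyl trans to the C9 chain) | C[C@]1(CCCI)C(=O)CC[C@H](C(=O)OC(C)(C)C)[C@@H]1CCO[Si](C)(C)C(C)(C)C
F2 | step 6 | keto phosphonate: the ketone of F1 with the chain CH2CH2CH2–CH(PO(OEt)2)CO2tBu at C10 (epimers at C4) | C[C@]1(CCCC(C(=O)OC(C)(C)C)P(=O)(OCC)OCC)C(=O)CC[C@H](C(=O)OC(C)(C)C)[C@@H]1CCO[Si](C)(C)C(C)(C)C
F3 | step 8 | di-tert-butyl 12-[(tert-butyldimethylsilyl)oxy]-13,14,15,16-tetranorlabd-5-ene-17,19-dioate (4α-methyl, 4β-ester, 8β-ester) | C[C@]12CCC[C@](C)(C(=O)OC(C)(C)C)C1=CC[C@H](C(=O)OC(C)(C)C)[C@@H]2CCO[Si](C)(C)C(C)(C)C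
F4 | step 12 | di-tert-butyl 12-iodo-13,14,15,16-tetranorlabdane-17,19-dioate | C[C@]12CCC[C@](C)(C(=O)OC(C)(C)C)[C@@H]1CC[C@@H](C(=O)OC(C)(C)C)[C@@H]2CCI
F5 | step 12 | di-tert-butyl 13-(phenylsulfanyl)labdan-16,15-olide-17,19-dioate (epimers at C13) | C[C@]12CCC[C@](C)(C(=O)OC(C)(C)C)[C@@H]1CC[C@@H](C(=O)OC(C)(C)C)[C@@H]2CCC1(Sc3ccccc3)CCOC1=O
F6 | step 12 | di-tert-butyl 13-(phenylsulfinyl)labdan-16,15-olide-17,19-dioate | C[C@]12CCC[C@](C)(C(=O)OC(C)(C)C)[C@@H]1CC[C@@H](C(=O)OC(C)(C)C)[C@@H]2CCC1(S(=O)c3ccccc3)CCOC1=O
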